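**Strategy**

The two halves of the target are mirror images of one hydroxylated bicyclic lactone, so one route is run twice with antipodal catalysts. It rests on the ring A (cyclohexane) bond between the isopropyl-bearing carbon and its ring CH2 neighbour; this CH2 lies β to the carbinol carbon, a ketone at that stage. In one operation, visible-light decarboxylation of an α-isopropyl carboxylic acid gives a secondary radical that closes 6-endo onto a vinyl ketone, forming ring A and resetting the isopropyl stereocentre trans to its neighbour. The precursor is an open-chain acid with a silyl-protected hydroxymethyl stereocentre and a tert-butyl β-keto ester vinyl ketone.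

Key step: step 7

Remarks on the chemistry (assumptions):
- The two bicyclic halves have opposite configuration at all four ring stereocentres; steps 2–15 (series A) are therefore repeated as steps 17–30 (series B) with the antipodal organocatalyst.
- tert-Butyl 4-oxobutanoate, tert-butyl 2-(bromomethyl)acrylate and both antipodes of the prolinol silyl ether are taken as purchasable.
- The carbon between the two carbonyl groups of 12, 13, 31 and 32 is configurationally labile; these compounds are handled as epimer (and enol) mixtures and are written without a descriptor at that carbon (nor at the carbinol carbon of 12 and 31).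
- The hydroxymethyl group is carried as a TBDPS ether: a benzyl ether would offer the radical of step 7 a benzylic hydrogen in a 1,5 relationship and could not be removed later without hydrogenating alkenes.
- Bicyclic compounds use 2-benzoxepine numbering: C-1 lactone carbonyl, O-2, C-3, C-4 (carboxyl-bearing), C-5, C-5a, C-6 (isopropyl), C-7, C-8, C-9 (carbinol), C-9a.

**Route**

Step 1
Reactants: 1 isobutyraldehyde (2-methylpropanal); 2 nitromethane
Product: 5 (E)-3-methyl-1-nitrobut-1-ene, via nitro alcohol 3 (not isolated), via its mesylate 4 (not isolated)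
Conditions: MeNO2 (3 equiv), 1,1,3,3-tetramethylguanidine (5 mol %), THF, 0 °C; concentrate; MsCl, Et3N, CH2Cl2, 0 °C
Reagents that add atoms: none
Why: Base-catalysed Henry (nitroaldol) addition, then mesylation and E1cB elimination, should give the conjugated nitroalkene as its more stable E isomer; no stereocentre is carried on.

Step 2
Reactants: 6 tert-butyl 4-oxobutanoate; 5 (E)-3-methyl-1-nitrobut-1-ene
Product: 8 tert-butyl (3S,4S)-3-(hydroxymethyl)-5-methyl-4-(nitromethyl)hexanoate, via aldehyde adduct 7 (not isolated)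
Conditions: (R)-2-[diphenyl(trimethylsilyloxy)methyl]pyrrolidine (10 mol %), 4-nitrophenol (10 mol %), toluene, 0 °C to rt; then NaBH4, MeOH, 0 °C
Reagents that add atoms: none
Why: Enamine-catalysed Michael addition of an aldehyde to a nitroalkene with a diarylprolinol silyl ether: the bulky diphenyl(silyloxy)methyl group blocks one face of the anti-enamine, so the R catalyst should give C-3 as S, the compact transition state gives the syn adduct (C-4, erased in step 7), and NaBH4 reduction in the same flask removes the epimerisable aldehyde while the tert-butyl ester resists lactonisation.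

Step 3
Reactants: 8 tert-butyl (3S,4S)-3-(hydroxymethyl)-5-methyl-4-(nitromethyl)hexanoate
Product: 9 tert-butyl (3S,4S)-3-{[tert-butyl(diphenyl)silyl]oxymethyl}-5-methyl-4-(nitromethyl)hexanoate
Conditions: TBDPSCl, imidazole, CH2Cl2, rt
Reagents that add atoms: tert-butyl(chloro)diphenylsilane, CC(C)(C)[Si](Cl)(c1ccccc1)c1ccccc1
Why: Imidazole-assisted silylation of a primary alcohol, giving an ether that survives the acetic acid of step 4; no stereocentre is touched.

Step 4
Reactants: 9 tert-butyl (3S,4S)-3-{[tert-butyl(diphenyl)silyl]oxymethyl}-5-methyl-4-(nitromethyl)hexanoate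
Product: 10 (2S,3S)-5-tert-butoxy-3-{[tert-butyl(diphenyl)silyl]oxymethyl}-5-oxo-2-(propan-2-yl)pentanoic acid
Conditions: NaNO2 (3 equiv), AcOH (10 equiv), DMSO, 35 °C
Reagents that add atoms: sodium nitrite, [Na+].[O-]N=O
Why: Nitrosative conversion of a primary nitroalkane into a carboxylic acid (nitronate nitrosation to the nitrolic acid, then nitrile oxide and hydrolysis) under weakly acidic conditions that should leave the silyl ether, the tert-butyl ester and the adjacent stereocentre alone.

Step 5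
Reactants: 10 (2S,3S)-5-tert-butoxy-3-{[tert-butyl(diphenyl)silyl]oxymethyl}-5-oxo-2-(propan-2-yl)pentanoic acid; 11 acrolein (prop-2-enal)
Product: 12 (2S,3R)-4-(tert-butoxycarbonyl)-3-{[tert-butyl(diphenyl)silyl]oxymethyl}-5-hydroxy-2-(propan-2-yl)hept-6-enoic acid (mixture of C-4/C-5 diastereomers)
Conditions: LDA (2.3 equiv), THF, −78 °C; acrolein (1.5 equiv), −78 °C; AcOH, −78 °C; crude taken on at once
Reagents that add atoms: none
Why: Aldol addition of a carboxylate/ester-enolate dianion: the second equivalent of LDA removes a proton from the unhindered CH2 of the tert-butyl ester (the carboxylate shields the hindered α-CH) and the enolate adds 1,2 to acrolein at low temperature; the two new centres are uncontrolled and irrelevant, since one is oxidised next and the other becomes the labile β-keto ester carbon.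

Step 6
Reactants: 12 (2S,3R)-4-(tert-butoxycarbonyl)-3-{[tert-butyl(diphenyl)silyl]oxymethyl}-5-hydroxy-2-(propan-2-yl)hept-6-enoic acid
Product: 13 (2S,3R)-4-(tert-butoxycarbonyl)-3-{[tert-butyl(diphenyl)silyl]oxymethyl}-5-oxo-2-(propan-2-yl)hept-6-enoic acid (C-4 epimers and enol)
Conditions: Dess–Martin periodinane (1.3 equiv), NaHCO3, CH2Cl2, 0 °C
Reagents that add atoms: none
Why: Dess–Martin oxidation of the allylic β-hydroxy ester to the β-keto ester vinyl ketone under buffered, non-basic conditions that the free acid, the silyl ether and the sensitive enone should tolerate, done before the δ-hydroxy acid can lactonise.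

Step 7
Reactants: 13 (2S,3R)-4-(tert-butoxycarbonyl)-3-{[tert-butyl(diphenyl)silyl]oxymethyl}-5-oxo-2-(propan-2-yl)hept-6-enoic acid
Product: 14 tert-butyl (1S,2R,3R)-2-{[tert-butyl(diphenyl)silyl]oxymethyl}-6-oxo-3-(propan-2-yl)cyclohexane-1-carboxylate (all-trans)
Conditions: Ir[dF(CF3)ppy]2(dtbbpy)PF6 (2 mol %), K2HPO4 (1 equiv), MeCN/H2O (9:1), 10 mM, degassed, blue LEDs (450 nm), rt
Reagents that add atoms: none
Why: The photoexcited trivalent iridium complex oxidises the carboxylate of 13, CO2 is lost, and the nucleophilic secondary radical on the isopropyl-bearing carbon adds to the unsubstituted terminus of the vinyl ketone; the α-keto radical so formed is reduced by the divalent iridium species to the enolate, which is protonated. The closest known reaction type is the photoredox decarboxylative Giese (conjugate) addition of aliphatic acids to enones, used here intramolecularly. Ring A closes in the 6-endo-trig mode, because the 5-exo path would need attack at the acyl-bearing alkene carbon, which is mismatched in polarity for an alkyl radical. The new isopropyl stereocentre (C-3, R) is set by a chair-like transition state with the isopropyl and silyloxymethyl groups both equatorial, i.e. trans, and the labile β-keto ester carbon then settles as the all-equatorial epimer (C-1, S). The step needs the carboxylate, not the β-keto ester, to be oxidised and ring closure to outrun intermolecular addition and hydrogen transfer: the carboxylic acid is the only group ionised by one equivalent of phosphate in aqueous acetonitrile, the TBDPS ether offers no weak C–H bond in a 1,5 relationship to the radical, and high dilution does the rest.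

Step 8
Reactants: 14 tert-butyl (1S,2R,3R)-2-{[tert-butyl(diphenyl)silyl]oxymethyl}-6-oxo-3-(propan-2-yl)cyclohexane-1-carboxylate
Product: 15 tert-butyl (1S,2R,3R)-2-{[tert-butyl(diphenyl)silyl]oxymethyl}-6-methylidene-3-(propan-2-yl)cyclohexane-1-carboxylate
Conditions: Zn, CH2Br2, TiCl4 (reagent pre-formed in THF at 5 °C), CH2Cl2, 0 °C to rt
Reagents that add atoms: dibromomethane, BrCBr
Why: Takai–Lombardo methylenation: the non-basic zinc/titanium methylene reagent adds to the Lewis-acid-activated ketone and eliminates to the alkene without enolate formation, so the acidic β-keto ester should react at the ketone only and the three ring stereocentres stay all-equatorial.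

Step 9
Reactants: 15 tert-butyl (1S,2R,3R)-2-{[tert-butyl(diphenyl)silyl]oxymethyl}-6-methylidene-3-(propan-2-yl)cyclohexane-1-carboxylate
Product: 16 tert-butyl (1S,2R,3R)-2-(hydroxymethyl)-6-methylidene-3-(propan-2-yl)cyclohexane-1-carboxylate
Conditions: HF·pyridine, pyridine, THF, 0 °C to rt
Reagents that add atoms: none
Why: Fluoride cleavage of the silyl ether (Si–F bond formation) under buffered conditions that should neither isomerise the β,γ-unsaturated ester nor cleave the tert-butyl ester.

Step 10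
Reactants: 16 tert-butyl (1S,2R,3R)-2-(hydroxymethyl)-6-methylidene-3-(propan-2-yl)cyclohexane-1-carboxylate
Product: 17 tert-butyl (1S,2R,3R)-2-formyl-6-methylidene-3-(propan-2-yl)cyclohexane-1-carboxylate
Conditions: Dess–Martin periodinane, NaHCO3, CH2Cl2, 0 °C
Reagents that add atoms: none
Why: Dess–Martin oxidation of the primary alcohol under neutral conditions; the formyl-bearing carbon is equatorial and trans to both neighbours, hence the thermodynamic epimer and not at risk.

Step 11
Reactants: 17 tert-butyl (1S,2R,3R)-2-formyl-6-methylidene-3-(propan-2-yl)cyclohexane-1-carboxylate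
Product: 18 tert-butyl (1S,2R,3R)-2-ethenyl-6-methylidene-3-(propan-2-yl)cyclohexane-1-carboxylate
Conditions: Ph3PCH3Br, KHMDS, THF, −78 to 0 °C
Reagents that add atoms: methyltriphenylphosphonium bromide, [Br-].C[P+](c1ccccc1)(c1ccccc1)c1ccccc1
Why: Wittig methylenation of the aldehyde with a slight excess of ylide at low temperature, fast enough to spare the ester α-hydrogen; stereocentres are unchanged.

Step 12
Reactants: 18 tert-butyl (1S,2R,3R)-2-ethenyl-6-methylidene-3-(propan-2-yl)cyclohexane-1-carboxylate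
Product: 20 (1S,2R,3R)-2-ethenyl-6-methylidene-3-(propan-2-yl)cyclohexane-1-carboxylic acid, via its trimethylsilyl ester 19 (not isolated)
Conditions: TMSOTf, 2,6-lutidine, CH2Cl2, 0 °C to rt; then aqueous pH 5 buffer
Reagents that add atoms: none
Why: Silyl-triflate cleavage of a tert-butyl ester (O-silylation, loss of isobutene to the buffered base) and hydrolysis of the silyl ester on work-up, a non-protic method chosen so that the exocyclic alkene is not protonated and isomerised.

Step 13
Reactants: 20 (1S,2R,3R)-2-ethenyl-6-methylidene-3-(propan-2-yl)cyclohexane-1-carboxylic acid; 21 tert-butyl 2-(bromomethyl)prop-2-enoate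
Product: 22 2-(tert-butoxycarbonyl)prop-2-en-1-yl (1S,2R,3R)-2-ethenyl-6-methylidene-3-(propan-2-yl)cyclohexane-1-carboxylate
Conditions: KHCO3, DMF, rt
Reagents that add atoms: none
Why: O-alkylation of the carboxylate by a reactive allylic bromide (SN2, the SN2′ path giving the same product) under hydrogencarbonate conditions too mild to conjugate the alkene or epimerise C-1.

Step 14
Reactants: 22 2-(tert-butoxycarbonyl)prop-2-en-1-yl (1S,2R,3R)-2-ethenyl-6-methylidene-3-(propan-2-yl)cyclohexane-1-carboxylate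
Product: 23 tert-butyl (5aS,6R,9aS)-9-methylidene-1-oxo-6-(propan-2-yl)-1,3,5a,6,7,8,9,9a-octahydro-2-benzoxepine-4-carboxylate
Conditions: second-generation Hoveyda–Grubbs catalyst (H2IMes)Cl2Ru=CH(C6H4-2-OiPr) (5 mol %), toluene, 5 mM, 80 °C
Reagents that add atoms: none
Why: Ring-closing metathesis: the catalyst loads on the monosubstituted vinyl group and closes onto the 2-substituted acrylate with loss of ethene; the seven-membered ring can hold only the cis ring alkene, which is the required geometry, and the hindered exocyclic methylene should not take part.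

Step 15
Reactants: 23 tert-butyl (5aS,6R,9aS)-9-methylidene-1-oxo-6-(propan-2-yl)-1,3,5a,6,7,8,9,9a-octahydro-2-benzoxepine-4-carboxylate
Product: 24 tert-butyl (5aS,6R,9S,9aS)-9-hydroxy-9-(hydroxymethyl)-1-oxo-6-(propan-2-yl)-1,3,5a,6,7,8,9,9a-octahydro-2-benzoxepine-4-carboxylate
Conditions: OsO4 (2 mol %), NMO (1.1 equiv), acetone/H2O (5:1), 0 °C; Na2SO3
Reagents that add atoms: N-methylmorpholine N-oxide, C[N+]1([O-])CCOCC1; water, O
Why: Catalytic osmium tetroxide dihydroxylation of the electron-rich 1,1-disubstituted alkene in preference to the conjugated ring alkene; the bulky reagent should approach the exocyclic alkene from the equatorial side, away from the 1,3-related axial hydrogens on C-5a and C-7, so the tertiary hydroxyl becomes equatorial (trans to the C-9a carbonyl) and the CH2OH axial (C-9, S).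

Step 16
Reactants: 24 tert-butyl (5aS,6R,9S,9aS)-9-hydroxy-9-(hydroxymethyl)-1-oxo-6-(propan-2-yl)-1,3,5a,6,7,8,9,9a-octahydro-2-benzoxepine-4-carboxylate
Product: 26 (5aS,6R,9S,9aS)-1-oxo-6-(propan-2-yl)-9-(triethylsilyloxy)-9-[(triethylsilyloxy)methyl]-1,3,5a,6,7,8,9,9a-octahydro-2-benzoxepine-4-carboxylic acid, via its triethylsilyl ester 25 (not isolated)
Conditions: TESOTf (4 equiv), 2,6-lutidine (6 equiv), CH2Cl2, 0 °C to rt; then THF/aqueous pH 7 buffer, rt
Reagents that add atoms: triethylsilyl trifluoromethanesulfonate, CC[Si](CC)(CC)OS(=O)(=O)C(F)(F)F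
Why: Silyl-triflate chemistry used twice in one flask: TESOTf silylates the primary and the tertiary hydroxyl and cleaves the tert-butyl ester to its silyl ester (loss of isobutene), and mild hydrolysis frees only the carboxylic acid, silyl esters being far more labile than silyl ethers.

Step 17
Reactants: 6 tert-butyl 4-oxobutanoate; 5 (E)-3-methyl-1-nitrobut-1-ene
Product: 28 tert-butyl (3R,4R)-3-(hydroxymethyl)-5-methyl-4-(nitromethyl)hexanoate, via aldehyde adduct 27 (not isolated)
Conditions: (S)-2-[diphenyl(trimethylsilyloxy)methyl]pyrrolidine (10 mol %), 4-nitrophenol (10 mol %), toluene, 0 °C to rt; then NaBH4, MeOH, 0 °C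
Reagents that add atoms: none
Why: Mirror image of step 2: enamine-catalysed Michael addition in which the S catalyst exposes the opposite enamine face and should give C-3 as R (syn adduct), followed by NaBH4 reduction in the same flask.

Step 18
Reactants: 28 tert-butyl (3R,4R)-3-(hydroxymethyl)-5-methyl-4-(nitromethyl)hexanoate
Product: 29 tert-butyl (3R,4R)-3-{[tert-butyl(diphenyl)silyl]oxymethyl}-5-methyl-4-(nitromethyl)hexanoate
Conditions: TBDPSCl, imidazole, CH2Cl2, rt
Reagents that add atoms: tert-butyl(chloro)diphenylsilane, CC(C)(C)[Si](Cl)(c1ccccc1)c1ccccc1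
Why: Silylation of the primary alcohol as in step 3; no stereocentre is touched.

Step 19
Reactants: 29 tert-butyl (3R,4R)-3-{[tert-butyl(diphenyl)silyl]oxymethyl}-5-methyl-4-(nitromethyl)hexanoate
Product: 30 (2R,3R)-5-tert-butoxy-3-{[tert-butyl(diphenyl)silyl]oxymethyl}-5-oxo-2-(propan-2-yl)pentanoic acid
Conditions: NaNO2 (3 equiv), AcOH (10 equiv), DMSO, 35 °C
Reagents that add atoms: sodium nitrite, [Na+].[O-]N=O
Why: Nitrosative nitro-to-carboxyl conversion as in step 4; the stereocentres are not involved.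

Step 20
Reactants: 30 (2R,3R)-5-tert-butoxy-3-{[tert-butyl(diphenyl)silyl]oxymethyl}-5-oxo-2-(propan-2-yl)pentanoic acid; 11 acrolein
Product: 31 (2R,3S)-4-(tert-butoxycarbonyl)-3-{[tert-butyl(diphenyl)silyl]oxymethyl}-5-hydroxy-2-(propan-2-yl)hept-6-enoic acid (mixture of C-4/C-5 diastereomers)
Conditions: LDA (2.3 equiv), THF, −78 °C; acrolein (1.5 equiv), −78 °C; AcOH, −78 °C; crude taken on at once
Reagents that add atoms: none
Why: Dianion aldol addition to acrolein as in step 5; the new centres are uncontrolled and are removed or made labile in the next step.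

Step 21
Reactants: 31 (2R,3S)-4-(tert-butoxycarbonyl)-3-{[tert-butyl(diphenyl)silyl]oxymethyl}-5-hydroxy-2-(propan-2-yl)hept-6-enoic acid
Product: 32 (2R,3S)-4-(tert-butoxycarbonyl)-3-{[tert-butyl(diphenyl)silyl]oxymethyl}-5-oxo-2-(propan-2-yl)hept-6-enoic acid (C-4 epimers and enol)
Conditions: Dess–Martin periodinane (1.3 equiv), NaHCO3, CH2Cl2, 0 °C
Reagents that add atoms: none
Why: Dess–Martin oxidation to the β-keto ester vinyl ketone as in step 6.

Step 22
Reactants: 32 (2R,3S)-4-(tert-butoxycarbonyl)-3-{[tert-butyl(diphenyl)silyl]oxymethyl}-5-oxo-2-(propan-2-yl)hept-6-enoic acid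
Product: 33 tert-butyl (1R,2S,3S)-2-{[tert-butyl(diphenyl)silyl]oxymethyl}-6-oxo-3-(propan-2-yl)cyclohexane-1-carboxylate (all-trans)
Conditions: Ir[dF(CF3)ppy]2(dtbbpy)PF6 (2 mol %), K2HPO4 (1 equiv), MeCN/H2O (9:1), 10 mM, degassed, blue LEDs (450 nm), rt
Reagents that add atoms: none
Why: Mirror image of step 7, the same photoredox decarboxylative 6-endo Giese cyclisation (carboxylate oxidation by the excited trivalent iridium complex, loss of CO2, radical addition to the vinyl ketone terminus, reduction by the divalent iridium species, protonation), with the chair-like transition state placing isopropyl and silyloxymethyl equatorial so that C-3 is formed S and the β-keto ester carbon settles all-equatorial.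

Step 23
Reactants: 33 tert-butyl (1R,2S,3S)-2-{[tert-butyl(diphenyl)silyl]oxymethyl}-6-oxo-3-(propan-2-yl)cyclohexane-1-carboxylate
Product: 34 tert-butyl (1R,2S,3S)-2-{[tert-butyl(diphenyl)silyl]oxymethyl}-6-methylidene-3-(propan-2-yl)cyclohexane-1-carboxylate
Conditions: Zn, CH2Br2, TiCl4 (reagent pre-formed in THF at 5 °C), CH2Cl2, 0 °C to rt
Reagents that add atoms: dibromomethane, BrCBr
Why: Takai–Lombardo methylenation of the ketone as in step 8, non-basic so that the ring stereocentres are kept.

Step 24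
Reactants: 34 tert-butyl (1R,2S,3S)-2-{[tert-butyl(diphenyl)silyl]oxymethyl}-6-methylidene-3-(propan-2-yl)cyclohexane-1-carboxylate
Product: 35 tert-butyl (1R,2S,3S)-2-(hydroxymethyl)-6-methylidene-3-(propan-2-yl)cyclohexane-1-carboxylate
Conditions: HF·pyridine, pyridine, THF, 0 °C to rt
Reagents that add atoms: none
Why: Fluoride cleavage of the silyl ether as in step 9.

Step 25
Reactants: 35 tert-butyl (1R,2S,3S)-2-(hydroxymethyl)-6-methylidene-3-(propan-2-yl)cyclohexane-1-carboxylate
Product: 36 tert-butyl (1R,2S,3S)-2-formyl-6-methylidene-3-(propan-2-yl)cyclohexane-1-carboxylate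
Conditions: Dess–Martin periodinane, NaHCO3, CH2Cl2, 0 °C
Reagents that add atoms: none
Why: Dess–Martin oxidation of the primary alcohol as in step 10; the equatorial aldehyde is the stable epimer.

Step 26
Reactants: 36 tert-butyl (1R,2S,3S)-2-formyl-6-methylidene-3-(propan-2-yl)cyclohexane-1-carboxylate
Product: 37 tert-butyl (1R,2S,3S)-2-ethenyl-6-methylidene-3-(propan-2-yl)cyclohexane-1-carboxylate
Conditions: Ph3PCH3Br, KHMDS, THF, −78 to 0 °C
Reagents that add atoms: methyltriphenylphosphonium bromide, [Br-].C[P+](c1ccccc1)(c1ccccc1)c1ccccc1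
Why: Wittig methylenation of the aldehyde as in step 11; stereocentres unchanged.

Step 27
Reactants: 37 tert-butyl (1R,2S,3S)-2-ethenyl-6-methylidene-3-(propan-2-yl)cyclohexane-1-carboxylate
Product: 39 (1R,2S,3S)-2-ethenyl-6-methylidene-3-(propan-2-yl)cyclohexane-1-carboxylic acid, via its trimethylsilyl ester 38 (not isolated)
Conditions: TMSOTf, 2,6-lutidine, CH2Cl2, 0 °C to rt; then aqueous pH 5 buffer
Reagents that add atoms: none
Why: Silyl-triflate cleavage of the tert-butyl ester and hydrolysis of the silyl ester as in step 12.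

Step 28
Reactants: 39 (1R,2S,3S)-2-ethenyl-6-methylidene-3-(propan-2-yl)cyclohexane-1-carboxylic acid; 21 tert-butyl 2-(bromomethyl)prop-2-enoate
Product: 40 2-(tert-butoxycarbonyl)prop-2-en-1-yl (1R,2S,3S)-2-ethenyl-6-methylidene-3-(propan-2-yl)cyclohexane-1-carboxylate
Conditions: KHCO3, DMF, rt
Reagents that add atoms: none
Why: Carboxylate O-alkylation (SN2) by the allylic bromide as in step 13.

Step 29
Reactants: 40 2-(tert-butoxycarbonyl)prop-2-en-1-yl (1R,2S,3S)-2-ethenyl-6-methylidene-3-(propan-2-yl)cyclohexane-1-carboxylate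
Product: 41 tert-butyl (5aR,6S,9aR)-9-methylidene-1-oxo-6-(propan-2-yl)-1,3,5a,6,7,8,9,9a-octahydro-2-benzoxepine-4-carboxylate
Conditions: second-generation Hoveyda–Grubbs catalyst (H2IMes)Cl2Ru=CH(C6H4-2-OiPr) (5 mol %), toluene, 5 mM, 80 °C
Reagents that add atoms: none
Why: Ring-closing metathesis to the seven-membered unsaturated lactone as in step 14, the ring enforcing the cis alkene.

Step 30
Reactants: 41 tert-butyl (5aR,6S,9aR)-9-methylidene-1-oxo-6-(propan-2-yl)-1,3,5a,6,7,8,9,9a-octahydro-2-benzoxepine-4-carboxylate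
Product: 42 tert-butyl (5aR,6S,9R,9aR)-9-hydroxy-9-(hydroxymethyl)-1-oxo-6-(propan-2-yl)-1,3,5a,6,7,8,9,9a-octahydro-2-benzoxepine-4-carboxylate
Conditions: OsO4 (2 mol %), NMO (1.1 equiv), acetone/H2O (5:1), 0 °C; Na2SO3
Reagents that add atoms: N-methylmorpholine N-oxide, C[N+]1([O-])CCOCC1; water, O
Why: Catalytic osmium tetroxide dihydroxylation as in step 15, equatorial approach to the exocyclic alkene giving the equatorial tertiary hydroxyl and axial CH2OH (C-9, R).

Step 31
Reactants: 26 (5aS,6R,9S,9aS)-1-oxo-6-(propan-2-yl)-9-(triethylsilyloxy)-9-[(triethylsilyloxy)methyl]-1,3,5a,6,7,8,9,9a-octahydro-2-benzoxepine-4-carboxylic acid; 42 tert-butyl (5aR,6S,9R,9aR)-9-hydroxy-9-(hydroxymethyl)-1-oxo-6-(propan-2-yl)-1,3,5a,6,7,8,9,9a-octahydro-2-benzoxepine-4-carboxylate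
Product: 43 protected dimer, the 4-carboxylate of 26 esterified with the primary hydroxyl of 42 (two TES ethers and one tert-butyl ester retained)
Conditions: EDC·HCl (1.5 equiv), DMAP (0.3 equiv), CH2Cl2, 0 °C to rt
Reagents that add atoms: none
Why: Carbodiimide/DMAP (Steglich) esterification of the conjugated acid with the only reactive hydroxyl of 42, the primary CH2OH; the tertiary alcohol should not acylate and 26 has no free hydroxyl, so self-condensation is excluded and no stereocentre is touched.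

Step 32
Reactants: 43 protected dimer
Product: 44 CNP0340505.1 (target)
Conditions: TFA/CH2Cl2 (1:2), H2O (10 equiv), 0 °C
Reagents that add atoms: none
Why: Acidolysis: aqueous trifluoroacetic acid should remove the tert-butyl ester (as isobutene) and both triethylsilyl ethers in one operation, cold and short enough to leave the lactones, the linking ester and the tertiary alcohols intact.

**Compound list**

1 | isobutyraldehyde (2-methylpropanal) | CC(C)C=O | starting material
2 | nitromethane | C[N+](=O)[O-] | starting material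
3 | 3-methyl-1-nitrobutan-2-ol (racemic) | CC(C)C(O)C[N+](=O)[O-] | intermediate
4 | 3-methyl-1-nitrobutan-2-yl methanesulfonate (racemic) | CC(C)C(OS(C)(=O)=O)C[N+](=O)[O-] | intermediate
5 | (E)-3-methyl-1-nitrobut-1-ene | CC(C)/C=C/[N+](=O)[O-] | intermediate
6 | tert-butyl 4-oxobutanoate | O=CCCC(=O)OC(C)(C)C | starting material
7 | tert-butyl (3S,4S)-3-formyl-5-methyl-4-(nitromethyl)hexanoate | O=C[C@@H](CC(=O)OC(C)(C)C)[C@H](C(C)C)C[N+](=O)[O-] | intermediate
8 | tert-butyl (3S,4S)-3-(hydroxymethyl)-5-methyl-4-(nitromethyl)hexanoate | OC[C@@H](CC(=O)OC(C)(C)C)[C@H](C(C)C)C[N+](=O)[O-] | intermediate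
9 | tert-butyl (3S,4S)-3-{[tert-butyl(diphenyl)silyl]oxymethyl}-5-methyl-4-(nitromethyl)hexanoate | CC(C)(C)[Si](c1ccccc1)(c1ccccc1)OC[C@@H](CC(=O)OC(C)(C)C)[C@H](C(C)C)C[N+](=O)[O-] | intermediate
10 | (2S,3S)-5-tert-butoxy-3-{[tert-butyl(diphenyl)silyl]oxymethyl}-5-oxo-2-(propan-2-yl)pentanoic acid | CC(C)[C@H](C(=O)O)[C@@H](CO[Si](c1ccccc1)(c1ccccc1)C(C)(C)C)CC(=O)OC(C)(C)C | intermediate
11 | acrolein (prop-2-enal) | C=CC=O | starting material
12 | (2S,3R)-4-(tert-butoxycarbonyl)-3-{[tert-butyl(diphenyl)silyl]oxymethyl}-5-hydroxy-2-(propan-2-yl)hept-6-enoic acid, C-4/C-5 diastereomer mixture | CC(C)[C@H](C(=O)O)[C@@H](CO[Si](c1ccccc1)(c1ccccc1)C(C)(C)C)C(C(=O)OC(C)(C)C)C(O)C=C | intermediate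
13 | (2S,3R)-4-(tert-butoxycarbonyl)-3-{[tert-butyl(diphenyl)silyl]oxymethyl}-5-oxo-2-(propan-2-yl)hept-6-enoic acid, C-4 epimers/enol (key-step precursor) | CC(C)[C@H](C(=O)O)[C@@H](CO[Si](c1ccccc1)(c1ccccc1)C(C)(C)C)C(C(=O)OC(C)(C)C)C(=O)C=C | intermediate
14 | tert-butyl (1S,2R,3R)-2-{[tert-butyl(diphenyl)silyl]oxymethyl}-6-oxo-3-(propan-2-yl)cyclohexane-1-carboxylate, all-trans (key-step product) | CC(C)[C@H]1CCC(=O)[C@@H](C(=O)OC(C)(C)C)[C@@H]1CO[Si](c1ccccc1)(c1ccccc1)C(C)(C)C | intermediate
15 | tert-butyl (1S,2R,3R)-2-{[tert-butyl(diphenyl)silyl]oxymethyl}-6-methylidene-3-(propan-2-yl)cyclohexane-1-carboxylate | CC(C)[C@H]1CCC(=C)[C@@H](C(=O)OC(C)(C)C)[C@@H]1CO[Si](c1ccccc1)(c1ccccc1)C(C)(C)C | intermediate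
16 | tert-butyl (1S,2R,3R)-2-(hydroxymethyl)-6-methylidene-3-(propan-2-yl)cyclohexane-1-carboxylate | CC(C)[C@H]1CCC(=C)[C@@H](C(=O)OC(C)(C)C)[C@@H]1CO | intermediate
17 | tert-butyl (1S,2R,3R)-2-formyl-6-methylidene-3-(propan-2-yl)cyclohexane-1-carboxylate | CC(C)[C@H]1CCC(=C)[C@@H](C(=O)OC(C)(C)C)[C@@H]1C=O | intermediate
18 | tert-butyl (1S,2R,3R)-2-ethenyl-6-methylidene-3-(propan-2-yl)cyclohexane-1-carboxylate | CC(C)[C@H]1CCC(=C)[C@@H](C(=O)OC(C)(C)C)[C@@H]1C=C | intermediate
19 | trimethylsilyl (1S,2R,3R)-2-ethenyl-6-methylidene-3-(propan-2-yl)cyclohexane-1-carboxylate | CC(C)[C@H]1CCC(=C)[C@@H](C(=O)O[Si](C)(C)C)[C@@H]1C=C | intermediate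
20 | (1S,2R,3R)-2-ethenyl-6-methylidene-3-(propan-2-yl)cyclohexane-1-carboxylic acid | CC(C)[C@H]1CCC(=C)[C@@H](C(=O)O)[C@@H]1C=C | intermediate
21 | tert-butyl 2-(bromomethyl)prop-2-enoate | C=C(CBr)C(=O)OC(C)(C)C | starting material
22 | 2-(tert-butoxycarbonyl)prop-2-en-1-yl (1S,2R,3R)-2-ethenyl-6-methylidene-3-(propan-2-yl)cyclohexane-1-carboxylate | CC(C)[C@H]1CCC(=C)[C@@H](C(=O)OCC(=C)C(=O)OC(C)(C)C)[C@@H]1C=C | intermediate
23 | tert-butyl (5aS,6R,9aS)-9-methylidene-1-oxo-6-(propan-2-yl)-1,3,5a,6,7,8,9,9a-octahydro-2-benzoxepine-4-carboxylate | CC(C)[C@H]1CCC(=C)[C@H]2C(=O)OCC(C(=O)OC(C)(C)C)=C[C@H]12 | intermediate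
24 | tert-butyl (5aS,6R,9S,9aS)-9-hydroxy-9-(hydroxymethyl)-1-oxo-6-(propan-2-yl)-1,3,5a,6,7,8,9,9a-octahydro-2-benzoxepine-4-carboxylate | CC(C)[C@H]1CC[C@@](O)(CO)[C@H]2C(=O)OCC(C(=O)OC(C)(C)C)=C[C@H]12 | intermediate
25 | triethylsilyl (5aS,6R,9S,9aS)-1-oxo-6-(propan-2-yl)-9-(triethylsilyloxy)-9-[(triethylsilyloxy)methyl]-1,3,5a,6,7,8,9,9a-octahydro-2-benzoxepine-4-carboxylate | CC(C)[C@H]1CC[C@@](O[Si](CC)(CC)CC)(CO[Si](CC)(CC)CC)[C@H]2C(=O)OCC(C(=O)O[Si](CC)(CC)CC)=C[C@H]12 | intermediate
26 | (5aS,6R,9S,9aS)-1-oxo-6-(propan-2-yl)-9-(triethylsilyloxy)-9-[(triethylsilyloxy)methyl]-1,3,5a,6,7,8,9,9a-octahydro-2-benzoxepine-4-carboxylic acid | CC(C)[C@H]1CC[C@@](O[Si](CC)(CC)CC)(CO[Si](CC)(CC)CC)[C@H]2C(=O)OCC(C(=O)O)=C[C@H]12 | intermediate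
27 | tert-butyl (3R,4R)-3-formyl-5-methyl-4-(nitromethyl)hexanoate | O=C[C@H](CC(=O)OC(C)(C)C)[C@@H](C(C)C)C[N+](=O)[O-] | intermediate
28 | tert-butyl (3R,4R)-3-(hydroxymethyl)-5-methyl-4-(nitromethyl)hexanoate | OC[C@H](CC(=O)OC(C)(C)C)[C@@H](C(C)C)C[N+](=O)[O-] | intermediate
29 | tert-butyl (3R,4R)-3-{[tert-butyl(diphenyl)silyl]oxymethyl}-5-methyl-4-(nitromethyl)hexanoate | CC(C)(C)[Si](c1ccccc1)(c1ccccc1)OC[C@H](CC(=O)OC(C)(C)C)[C@@H](C(C)C)C[N+](=O)[O-] | intermediate
30 | (2R,3R)-5-tert-butoxy-3-{[tert-butyl(diphenyl)silyl]oxymethyl}-5-oxo-2-(propan-2-yl)pentanoic acid | CC(C)[C@@H](C(=O)O)[C@H](CO[Si](c1ccccc1)(c1ccccc1)C(C)(C)C)CC(=O)OC(C)(C)C | intermediate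
31 | (2R,3S)-4-(tert-butoxycarbonyl)-3-{[tert-butyl(diphenyl)silyl]oxymethyl}-5-hydroxy-2-(propan-2-yl)hept-6-enoic acid, C-4/C-5 diastereomer mixture | CC(C)[C@@H](C(=O)O)[C@H](CO[Si](c1ccccc1)(c1ccccc1)C(C)(C)C)C(C(=O)OC(C)(C)C)C(O)C=C | intermediate
32 | (2R,3S)-4-(tert-butoxycarbonyl)-3-{[tert-butyl(diphenyl)silyl]oxymethyl}-5-oxo-2-(propan-2-yl)hept-6-enoic acid, C-4 epimers/enol | CC(C)[C@@H](C(=O)O)[C@H](CO[Si](c1ccccc1)(c1ccccc1)C(C)(C)C)C(C(=O)OC(C)(C)C)C(=O)C=C | intermediate
33 | tert-butyl (1R,2S,3S)-2-{[tert-butyl(diphenyl)silyl]oxymethyl}-6-oxo-3-(propan-2-yl)cyclohexane-1-carboxylate, all-trans | CC(C)[C@@H]1CCC(=O)[C@H](C(=O)OC(C)(C)C)[C@H]1CO[Si](c1ccccc1)(c1ccccc1)C(C)(C)C | intermediate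
34 | tert-butyl (1R,2S,3S)-2-{[tert-butyl(diphenyl)silyl]oxymethyl}-6-methylidene-3-(propan-2-yl)cyclohexane-1-carboxylate | CC(C)[C@@H]1CCC(=C)[C@H](C(=O)OC(C)(C)C)[C@H]1CO[Si](c1ccccc1)(c1ccccc1)C(C)(C)C | intermediate
35 | tert-butyl (1R,2S,3S)-2-(hydroxymethyl)-6-methylidene-3-(propan-2-yl)cyclohexane-1-carboxylate | CC(C)[C@@H]1CCC(=C)[C@H](C(=O)OC(C)(C)C)[C@H]1CO | intermediate
36 | tert-butyl (1R,2S,3S)-2-formyl-6-methylidene-3-(propan-2-yl)cyclohexane-1-carboxylate | CC(C)[C@@H]1CCC(=C)[C@H](C(=O)OC(C)(C)C)[C@H]1C=O | intermediate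
37 | tert-butyl (1R,2S,3S)-2-ethenyl-6-methylidene-3-(propan-2-yl)cyclohexane-1-carboxylate | CC(C)[C@@H]1CCC(=C)[C@H](C(=O)OC(C)(C)C)[C@H]1C=C | intermediate
38 | trimethylsilyl (1R,2S,3S)-2-ethenyl-6-methylidene-3-(propan-2-yl)cyclohexane-1-carboxylate | CC(C)[C@@H]1CCC(=C)[C@H](C(=O)O[Si](C)(C)C)[C@H]1C=C | intermediate
39 | (1R,2S,3S)-2-ethenyl-6-methylidene-3-(propan-2-yl)cyclohexane-1-carboxylic acid | CC(C)[C@@H]1CCC(=C)[C@H](C(=O)O)[C@H]1C=C | intermediate
40 | 2-(tert-butoxycarbonyl)prop-2-en-1-yl (1R,2S,3S)-2-ethenyl-6-methylidene-3-(propan-2-yl)cyclohexane-1-carboxylate | CC(C)[C@@H]1CCC(=C)[C@H](C(=O)OCC(=C)C(=O)OC(C)(C)C)[C@H]1C=C | intermediate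
41 | tert-butyl (5aR,6S,9aR)-9-methylidene-1-oxo-6-(propan-2-yl)-1,3,5a,6,7,8,9,9a-octahydro-2-benzoxepine-4-carboxylate | CC(C)[C@@H]1CCC(=C)[C@@H]2C(=O)OCC(C(=O)OC(C)(C)C)=C[C@@H]12 | intermediate
42 | tert-butyl (5aR,6S,9R,9aR)-9-hydroxy-9-(hydroxymethyl)-1-oxo-6-(propan-2-yl)-1,3,5a,6,7,8,9,9a-octahydro-2-benzoxepine-4-carboxylate | CC(C)[C@@H]1CC[C@](O)(CO)[C@@H]2C(=O)OCC(C(=O)OC(C)(C)C)=C[C@@H]12 | intermediate
43 | protected dimer: [(5aR,6S,9R,9aR)-4-(tert-butoxycarbonyl)-9-hydroxy-1-oxo-6-(propan-2-yl)-1,3,5a,6,7,8,9,9a-octahydro-2-benzoxepin-9-yl]methyl ester of acid 26 | CC(C)[C@H]1CC[C@@](O[Si](CC)(CC)CC)(CO[Si](CC)(CC)CC)[C@H]2C(=O)OCC(C(=O)OC[C@@]3(O)CC[C@@H](C(C)C)[C@@H]4C=C(C(=O)OC(C)(C)C)COC(=O)[C@H]43)=C[C@H]12 | intermediate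
44 | CNP0340505.1: [(5aR,6S,9R,9aR)-4-carboxy-9-hydroxy-1-oxo-6-(propan-2-yl)-1,3,5a,6,7,8,9,9a-octahydro-2-benzoxepin-9-yl]methyl (5aS,6R,9S,9aS)-9-hydroxy-9-(hydroxymethyl)-1-oxo-6-(propan-2-yl)-1,3,5a,6,7,8,9,9a-octahydro-2-benzoxepine-4-carboxylate | CC(C)[C@H]1CC[C@@](O)(CO)[C@H]2C(=O)OCC(C(=O)OC[C@@]3(O)CC[C@@H](C(C)C)[C@@H]4C=C(C(=O)O)COC(=O)[C@H]43)=C[C@H]12 | target

**Step count and risk**

Total: 32 steps (step 1 shared; steps 2–16 series A; steps 17–30 series B; steps 31–32 union). Longest linear sequence: 18 steps (steps 1–16, 31, 32).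

The three steps most likely to fail (each has a mirror-image twin in series B):

Step 7 (twin: step 22). What may go wrong: oxidation of the β-keto ester enolate in place of the carboxylate, intermolecular addition or oligomerisation of the vinyl ketone before ring closure, or weak trans selectivity at the isopropyl carbon. Fallback, a reductive instead of an oxidative entry to the same radical: starting from 13, condensation with N-hydroxyphthalimide (N,N′-diisopropylcarbodiimide, cat. DMAP, CH2Cl2) gives the N-acyloxyphthalimide ester F1. Under base-free photoreduction ([Ru(bpy)3](PF6)2, Hantzsch ester, CH2Cl2, blue LEDs) F1 takes up an electron, loses phthalimide anion and CO2, and the same secondary radical closes the same ring A bond 6-endo. The α-keto radical is quenched by hydrogen transfer from the dihydropyridine, and the route is rejoined at 14. In series B the same two operations lead from 32 through the enantiomeric N-acyloxyphthalimide ester F4 to 33.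

Step 8 (twin: step 23). What may go wrong: chelation or enolisation of the β-keto ester by titanium so that the ketone stays unreactive, or Lewis-acid loss of the tert-butyl ester. Fallback, a two-stage Peterson olefination: starting from 14, Me3SiCH2MgCl precomplexed with anhydrous CeCl3 (THF, −78 °C) should add to the ketone, organocerium reagents adding to β-dicarbonyl ketones in preference to deprotonating them, to give the β-hydroxysilane F2. Brief acid-promoted anti elimination (aqueous HF, MeCN, 0 °C) returns to the route at 15. In series B, 33 gives the enantiomeric β-hydroxysilane F5 and then 34.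

Step 15 (twin: step 30). What may go wrong: attack of the osmium reagent on the axial instead of the equatorial face of the exocyclic alkene, giving the C-9 epimer, and base-induced migration of the lactone onto the new primary hydroxyl during the reaction. Fallback, a stepwise anti-hydroxylation that reaches the same configuration by a different stereochemical principle: starting from 23, mCPBA (NaHCO3, CH2Cl2, 0 °C), a small electrophile that prefers the axial face of methylenecyclohexanes, gives the spiro-epoxide F3 with its oxygen axial. Acid-catalysed hydrolysis (cat. HClO4, THF/H2O, 0 °C) opens the protonated epoxide at the tertiary carbon with inversion, so the new hydroxyl is equatorial and the CH2OH axial, which is 24. In series B, 41 gives the enantiomeric spiro-epoxide F6 and then 42.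

**Further compounds**

F1 | step 7 | 1,3-dioxoisoindolin-2-yl (2S,3R)-4-(tert-butoxycarbonyl)-3-{[tert-butyl(diphenyl)silyl]oxymethyl}-5-oxo-2-(propan-2-yl)hept-6-enoate (N-acyloxyphthalimide ester of 13) | CC(C)[C@H](C(=O)ON1C(=O)c2ccccc2C1=O)[C@@H](CO[Si](c1ccccc1)(c1ccccc1)C(C)(C)C)C(C(=O)OC(C)(C)C)C(=O)C=C
F2 | step 8 | tert-butyl (1S,2R,3R)-2-{[tert-butyl(diphenyl)silyl]oxymethyl}-6-hydroxy-3-(propan-2-yl)-6-[(trimethylsilyl)methyl]cyclohexane-1-carboxylate (carbinol configuration not controlled) | CC(C)[C@H]1CCC(O)(C[Si](C)(C)C)[C@@H](C(=O)OC(C)(C)C)[C@@H]1CO[Si](c1ccccc1)(c1ccccc1)C(C)(C)C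
F3 | step 15 | spiro-epoxide of 23 at C-9 (spiro[2-benzoxepine-9,2′-oxirane]), oxirane oxygen axial and cis to C-1 | CC(C)[C@H]1CC[C@]3(CO3)[C@H]2C(=O)OCC(C(=O)OC(C)(C)C)=C[C@H]12
F4 | step 22 | enantiomer of F1 (N-acyloxyphthalimide ester of 32) | CC(C)[C@@H](C(=O)ON1C(=O)c2ccccc2C1=O)[C@H](CO[Si](c1ccccc1)(c1ccccc1)C(C)(C)C)C(C(=O)OC(C)(C)C)C(=O)C=C
F5 | step 23 | enantiomer of F2 (β-hydroxysilane from 33) | CC(C)[C@@H]1CCC(O)(C[Si](C)(C)C)[C@H](C(=O)OC(C)(C)C)[C@H]1CO[Si](c1ccccc1)(c1ccccc1)C(C)(C)C
F6 | step 30 | enantiomer of F3 (spiro-epoxide of 41) | CC(C)[C@@H]1CC[C@@]3(CO3)[C@@H]2C(=O)OCC(C(=O)OC(C)(C)C)=C[C@@H]12
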